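The south-west run, followed to 50.0 h, is read here as free catalyst turning starting material into target and other conformer into isomer of the product A, while the two conformers interconvert.

the same everywhere: free catalyst 2.1 mM

| charge | starting material | remark | time |
|---|---|---|---|
| south-west | 0.10 M | the very flask that is asked about, followed so far |  |
| south-east | 0.067 M | run made earlier |  |
| flask | 0.10 M |  | 10 d |

south-west run (percent of the starting material charged)

| time / h | isomer of the product A / % | target / % | starting material / % |
|---|---|---|---|
| 10.0 | 3.1 | 9.4 | 71.4 |
| 20.0 | 7.6 | 13.8 | 55.2 |
| 30.0 | 11.2 | 15.5 | 44.9 |
| 40.0 | 15.1 | 16.8 | 38.5 |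
| 50.0 | 15.8 | 17.3 | 33.5 |

south-east run (percent of the starting material charged)

| time / d | isomer of the product A / % | target / % | starting material / % |
|---|---|---|---|
| 0.333 | 2.3 | 7.5 | 76.2 |
| 1.04 | 9.9 | 15.7 | 48.6 |
| 1.67 | 14.7 | 16.3 | 38.1 |
| 3.00 | 18.5 | 18.1 | 27.8 |
| 4.00 | 19.9 | 17.7 | 25.5 |

(scatter of a reading: 0.3 percentage points)

- what may be going on: starting material <-> other conformer; starting material + free catalyst -> free catalyst + target; free catalyst + other conformer -> free catalyst + isomer of the product A; free catalyst -> spent catalyst; target + free catalyst <-> isomer of the product B + free catalyst

- ratio of isomer of the product A to target at 80 min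
- ratio of isomer of the product A to target at 15 h
- ratio of isomer of the product A to target at 10 d

1. The symmetric case is the zero of the scale: a free catalyst indifferent to the conformers makes isomer of the product A and target in the proportion of other conformer to starting material, here called the conformer ratio.

2. At 10.0 h the unread remainder of the charge gives a conformer ratio of 0.225. With straight growth the products have met half of that, so the product ratio implies a factor of 2.93 over the symmetric case. But straight growth is only assumed.

3. Increments avoid that assumption. From 30.0 h to 50.0 h isomer of the product A rises 4.6 percentage points and target 1.8 points, around a conformer ratio of 0.769. The selectivity factor s, the rate ratio of the two products per unit of conformer ratio, is therefore 3.32. Yet each reading is good only to 0.3 points, and isomer of the product B is hidden in the remainder, so s is rough, though it stands above the symmetric value.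

4. At 80 min, with the conformer ratio scaled in proportion to time from its value at 10.0 h, the product ratio is s times half of it, which gives 0.0500.

5. At 15 h the neighbouring readings give 0.440. For 10 d the south-east run, which matches the south-west run in fractions at 40.0 h, offers its last reading, a ratio of 1.12 at 4.00 d. Isomer of the product A was still gaining 1.4 points in that last day, so the doubt lies upward.

The forecast, holding that the “catalyst is therefore essentially dead by 10 d”, gives 0.04, 0.44 and 1.22, its first value differing from the 0.0500 reckoned here.

The flask gives 0.0520, 0.464 and 1.11.

    starting material ⇌ other conformer (K = 1.60, k = 0.0240 /h)
    starting material + free catalyst → free catalyst + target (k = 6.60 /M/h)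
    free catalyst + other conformer → free catalyst + isomer of the product A (k = 22.0 /M/h)
    free catalyst → spent catalyst (k = 0.0450 /h)
    target + free catalyst ⇌ isomer of the product B + free catalyst, rate k5*[free catalyst]*[target] forward; the back reaction follows from the equilibrium constant (K = 0.360, k = 2.30 /M/h)

At 10.0 d the flask holds a conformer ratio of 1.60, but dividing isomer of the product A over target plus isomer of the product B by s gives a mean of 0.315 met during the work. Free catalyst in the flask is down to 34.0% of its charge at 1.00 d, and a run without that loss reaches a ratio of 1.76 at 10 d instead of 1.11. The neighbour flask charged with 0.0084 M of free catalyst gives, by the same division, a mean of 0.170, lower than the mean of the flask.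

(All runs are calculated for substances that don't exist; scatter was added.)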